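At 3.00 min, the earliest time read, J (monomer in chains) already separates the earlier runs, which share their charge of E (monomer) and differ in Z (initiator) and X (a further species), while amber and ochre differ in their stopping time, 30 min against 8.0 min.

in all of them: E 0.038 M
- Tuesday's: Z 1 mol%; X 0.090 mM; run made earlier
- Monday's: Z 1 mol%; X 0.36 mM; run made earlier
- Thursday's: Z 2 mol%; X 0.18 mM; run made earlier
- amber: Z 1 mol%; X 0.18 mM; time 30 min
- ochre: Z 1 mol%; X 0.18 mM; time 8.0 min

- Tuesday's (time / min: J / %): 3.00: 31.7; 10.0: 40.8; 15.0: 37.6; 25.0: 30.6; 40.0: 19.1
- Monday's (time / min: J / %): 3.00: 7.9; 10.0: 14.1; 15.0: 13.1; 25.0: 10.3; 40.0: 7.6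
- Thursday's (time / min: J / %): 3.00: 50.8; 10.0: 53.3; 15.0: 48.6; 25.0: 38.6; 40.0: 24.6

(readings scatter by 0.5 percentage points)

- the average divides the monomer in chains by the number of chains begun, living and dead together
- the numbers in the tables scatter by 0.5 percentage points (one standard deviation)
- the earlier runs do not show the number of chains; that part of a forecast is a guess

- which of the two ends with the longer chains by the average number of monomer units in a chain (chains begun, living or dead) ("neither" if they lie within 10 %) (amber / ochre / neither)
- average number of monomer units in a chain (chains begun, living or dead) at the end, amber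
- average number of monomer units in a chain (chains begun, living or dead) at the end, ochre

1. Let s = ln(1/(1−J)) at that time, with J as a fraction of the E charged. Tuesday's run gives 0.381 and Thursday's 0.709, while Z minus X stands at 0.290 mM and 0.580 mM, so s per mM reads 1.31 mM⁻¹ and 1.22 mM⁻¹.

2. Thursday's run charges twice the X and twice the Z of Tuesday's, so Z minus any fixed multiple of X doubles as well, and the closeness of those two values does not test how many Z one X removes. As a working assumption, each X removes one Z and each remaining Z begins one chain. Amber and ochre then hold 0.200 mM of N, the chains begun, equal to Z charged minus X charged, the effective initiator concentration.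

3. The X of both flasks lies a fraction w = 0.667 of the way from Monday's run to Tuesday's. At 10.0 min, the reading nearest ochre's stop, this gives J = 31.9 %. At 30 min, Tuesday's run interpolates to 26.8 % and Monday's to 9.40 %, so amber has J = 21.0 %.

4. Length is J times the E charged over N: 39.9 for amber and 60.6 for ochre, so ochre is longer by more than the margin, and N cancels from that ratio.

5. The weak link is one X per Z, and Monday's run tests it: it reads s = 0.0823 on 0.0200 mM, which is 4.12 mM⁻¹, more than Tuesday's 1.31 mM⁻¹. Taking s proportional to Z minus a fixed multiple of X and solving Tuesday's and Monday's s for that multiple gives 0.875 X per Z, hence N = 0.223 mM. The interpolated values of J do not contain N, and with this N the lengths become 35.8 for amber and 54.5 for ochre.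

The forecast, by a separate reckoning, named ochre, with 38 (20 to 55) for amber and 55 (29 to 80) for ochre, holding that “X seems to kill initiator about 1:1”.

The flask gives 41.2 for amber and 62.0 for ochre, so ochre ends longer.

    E + Z → G + J (k = 7.30 L mol⁻¹ s⁻¹)
    E + G → J + G, rate k2*[G]*[E] (k = 12.0 L mol⁻¹ s⁻¹)
    J + G → E + G, rate k3*[G] as long as [J] is above zero (k = 0.0330 s⁻¹)
    Z + X → D (k = 9700 L mol⁻¹ s⁻¹)
    E → Q (k = 0.00340 s⁻¹)

G, the living end, stands at 2.00 × 10⁻⁴ M in amber and 2.00 × 10⁻⁴ M in ochre, which is N of the first reckoning, while J is 21.7 % against 32.7 %. In a neighbouring flask, amber with 1.1 × 10⁻⁴ M of X, N becomes 0.270 mM, and its J of 25.3 % over that N gives 35.6, where the flask itself stands at 35.6.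

(Readings and results are simulated with constants of no real substance; noise was put on by code.)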